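Assumption: locants C1–C15 are the germacranolide numbering of the target (C1 hemiketal carbon, C4 methyl-bearing ether carbon, C5=C6 enol-lactone alkene, C7=C11 butenolide alkene, C8 ester carbon, C10 methyl-bearing carbon, C12 lactone carbonyl, C13 acetoxymethyl carbon); the listed small starting materials, including both enantiomers of methyl 3-bromo-2-methylpropanoate, are taken as commercial.

**Retrosynthetic overview**
- Side chains last: the 4-hydroxytiglate comes from cross-metathesis of a C8 methacrylate, the C13 acetate from a silyl ether.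
- Key disconnection: C2–C3 plus the C4–O bridge. An acyclic α-bromo ketone closes onto the diene terminus of a dienyl butenolide, so the ten-membered carbocycle and the tetrahydrofuran hemiketal form in one radical–polar step that also sets C4 and C1.
- The diene (C3–C5) comes from methacrolein by vinylogous aldol condensation; the bromo ketone is unmasked from a methyl enol ether.
- C8–C9 is made by catalytic enantioselective addition of a dialkylzinc (C10 from a chiral bromo ester) to a butenolide aldehyde.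
- Ring order: butenolide first (carbomagnesiation/carboxylation of but-2-yne-1,4-diol), then the carbocycle and the oxygen bridge together.

**Route**

Step 1
Reactants: 1 but-2-yne-1,4-diol; 2 vinylmagnesium chloride; 3 carbon dioxide
Product: 6 4-ethenyl-3-(hydroxymethyl)furan-2(5H)-one, via alkenylmagnesium chelate 4 (not isolated), via hydroxy acid 5 (not isolated)
Conditions: 2 (4.5 equiv), THF/cyclohexane, reflux; CO2 (gas), −20 °C to rt; 2 M HCl
Reagents that add atoms: none
Why: Hydroxyl-directed anti-carbomagnesiation of a propargylic alcohol (Duboudin/Fallis type) puts vinyl on one alkyne carbon and magnesium on the other in a five-membered alkoxide chelate, so carboxylation places the acid cis to the CH2OH of the vinyl-bearing carbon and acid closes the butenolide carrying C6, C7, C11, C12, C13 and the C8=C9 handle; no stereocentre is formed.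

Step 2
Reactants: 6 4-ethenyl-3-(hydroxymethyl)furan-2(5H)-one
Product: 7 3-({[tert-butyl(dimethyl)silyl]oxy}methyl)-4-ethenylfuran-2(5H)-one
Conditions: TBSCl, imidazole, DMF, 0 °C to rt
Reagents that add atoms: tert-butyl(chloro)dimethylsilane, CC(C)(C)[Si](C)(C)Cl
Why: Standard silylation of the primary alcohol; a silyl ether at C13 (unlike an acetate) is not expelled from the silyloxyfuran or dienolate used in step 6 and prevents lactol formation with the aldehyde of step 3.

Step 3
Reactants: 7 3-({[tert-butyl(dimethyl)silyl]oxy}methyl)-4-ethenylfuran-2(5H)-one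
Product: 9 4-({[tert-butyl(dimethyl)silyl]oxy}methyl)-5-oxo-2,5-dihydrofuran-3-carbaldehyde, via ozonide 8 (not isolated)
Conditions: O3, CH2Cl2, −78 °C; Me2S, −78 °C to rt
Reagents that add atoms: ozone, [O-][O+]=O
Why: Ozonolysis cleaves the monosubstituted vinyl group far faster than the electron-poor tetrasubstituted butenolide alkene and gives the C8 aldehyde.

Step 4
Reactants: 10 methyl (2S)-3-bromo-2-methylpropanoate
Product: 11 (3S)-4-bromo-2-methoxy-3-methylbut-1-ene
Conditions: Cp2TiMe2 (2.5 equiv), toluene, 65 °C, dark; filtration through basic alumina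
Reagents that add atoms: dimethyltitanocene Cp2TiMe2, C[Ti](C)(C1C=CC=C1)C1C=CC=C1
Why: Petasis methylenation turns the ester carbonyl into a methyl enol ether (C1=C2, a masked bromomethyl ketone) under non-basic conditions, so the α-stereocentre (future C10) is retained.

Step 5
Reactants: 11 (3S)-4-bromo-2-methoxy-3-methylbut-1-ene; 9 4-({[tert-butyl(dimethyl)silyl]oxy}methyl)-5-oxo-2,5-dihydrofuran-3-carbaldehyde; 12 methacryloyl chloride
Product: 16 (1S,3R)-1-[4-({[tert-butyl(dimethyl)silyl]oxy}methyl)-5-oxo-2,5-dihydrofuran-3-yl]-4-methoxy-3-methylpent-4-en-1-yl 2-methylprop-2-enoate, via Grignard reagent 13 (not isolated), via dialkylzinc 14 (not isolated), via zinc alkoxide 15 (not isolated)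
Conditions: 11 (3.2 equiv), Mg, Et2O, 0 °C; ZnCl2 (1.6 equiv), then 1,4-dioxane, filter; 9 (1 equiv), (−)-MIB [(2S)-3-exo-morpholinoisoborneol, 5 mol%], toluene, −10 °C; then 12 (3 equiv), DMAP (0.2 equiv), 0 °C; aq. NaHCO3
Reagents that add atoms: none
Why: Amino-alcohol-catalysed enantioselective dialkylzinc addition (Noyori/Nugent type) sets C8 as S by catalyst control, as for aryl aldehydes (same CIP ranking O > sp2 carbon > alkyl > H), C10 (R) is carried in unchanged from 10, and acylating the zinc alkoxide in the same flask stops the C8 alkoxide from translactonising onto C12.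

Step 6
Reactants: 16 (1S,3R)-1-[4-({[tert-butyl(dimethyl)silyl]oxy}methyl)-5-oxo-2,5-dihydrofuran-3-yl]-4-methoxy-3-methylpent-4-en-1-yl 2-methylprop-2-enoate; 17 methacrolein
Product: 20 (1S,3R)-1-[(2Z)-4-({[tert-butyl(dimethyl)silyl]oxy}methyl)-2-(2-methylprop-2-en-1-ylidene)-5-oxo-2,5-dihydrofuran-3-yl]-4-methoxy-3-methylpent-4-en-1-yl 2-methylprop-2-enoate, via silyloxyfuran 18 (not isolated), via silyl aldol 19 (not isolated)
Conditions: TBSOTf (1.3 equiv), Et3N (3 equiv), CH2Cl2, −78 to 0 °C; 17 (2 equiv), −78 °C; DBU (3 equiv), −78 °C to rt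
Reagents that add atoms: none
Why: One-pot vinylogous Mukaiyama aldol addition of the in-situ 2-silyloxyfuran to the enal followed by base-induced loss of silanolate (Boukouvalas-type ylidenation) installs C5=C6 and the C3=C4 alkene; the Z geometry expected is of no consequence because it is corrected in step 8.

Step 7
Reactants: 20 (Z)-dienylidene butenolide enol ether from step 6
Product: 21 (1S,3R)-5-bromo-1-[(2Z)-4-({[tert-butyl(dimethyl)silyl]oxy}methyl)-2-(2-methylprop-2-en-1-ylidene)-5-oxo-2,5-dihydrofuran-3-yl]-3-methyl-4-oxopentyl 2-methylprop-2-enoate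
Conditions: NBS (1.05 equiv), NaHCO3, THF/H2O 4:1, −20 °C, dark
Reagents that add atoms: N-bromosuccinimide, O=C1CCC(=O)N1Br; water, O
Why: Electrophilic bromination of the methyl enol ether, by far the most nucleophilic alkene present, followed by hydrolysis of the bromo-oxocarbenium ion gives the bromomethyl ketone regiospecifically at C2 without enolising C10.

Step 8
Reactants: 21 (Z)-bromomethyl ketone from step 7
Product: 24 (1S,4R,5E,8S,10R)-13-{[tert-butyl(dimethyl)silyl]oxy}-1,4-epoxy-1-hydroxy-8-(2-methylprop-2-enoyloxy)germacra-5,7(11)-dien-12,6-olide, via E isomer 22 (not isolated), via oxocarbenium bromide 23 (not isolated)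
Conditions: fac-Ir(ppy)3 (2 mol%), 2,6-lutidine (2 equiv), MeCN/H2O 20:1, 2 mM, blue LEDs (450 nm), 25 °C, degassed
Reagents that add atoms: water, O
Why: Proposed new method: the excited iridium photocatalyst sensitises Z→E isomerisation of the dienyl enol lactone (the twisted, less conjugated E isomer 22 is the poorer triplet acceptor and builds up) and also reduces the C–Br bond; the electrophilic α-keto radical at C2 adds 10-endo to the diene terminus C3 of 22 (C2–C3, the key bond), the tertiary C4 radical is oxidised by the oxidised photocatalyst to the cation, the C1 carbonyl oxygen captures it across the ring through a five-membered transition state to give 23, and water adds at C1; C4 comes out 4R because allylic strain keeps C8–H in the butenolide plane, which puts the C9 arm and C3 on one face and brings the oxygen onto C4 from the ring interior on the face of the C8 ester, and C1 (S) follows because the oxygen bridge can only be cis; the closest known reactions are photoredox radical–polar crossover carbo-oxygenations of alkenes with α-bromo carbonyl compounds (formal [3+2] to tetrahydrofuranols and lactones), manganese triacetate ketone–alkene oxidative annulations and endo atom-transfer radical macrocyclisations of α-halo carbonyl compounds.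

Step 9
Reactants: 24 silyl-protected macrocyclic hemiketal from step 8
Product: 26 (1S,4R,5E,8S,10R)-13-acetoxy-1,4-epoxy-1-hydroxy-8-(2-methylprop-2-enoyloxy)germacra-5,7(11)-dien-12,6-olide, via primary alcohol 25 (not isolated)
Conditions: HF·pyridine, pyridine/THF, 0 °C to rt; then Ac2O, 0 °C
Reagents that add atoms: acetic anhydride, CC(=O)OC(C)=O
Why: Fluoride removes the primary silyl ether and the liberated primary allylic alcohol is acetylated selectively, the tertiary hemiketal hydroxyl being inert to Ac2O/pyridine without DMAP.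

Step 10
Reactants: 26 C13 acetate C8 methacrylate from step 9; 27 (2Z)-but-2-ene-1,4-diol
Product: 28 (1S,4R,5E,8S,10R)-13-acetoxy-1,4-epoxy-1-hydroxy-8-[(2E)-4-hydroxy-2-methylbut-2-enoyloxy]germacra-5,7(11)-dien-12,6-olide (CNP0154520.1)
Conditions: 27 (5 equiv), RuCl2(H2IMes)(=CH-2-iPrO-C6H4) (second-generation Hoveyda–Grubbs catalyst, 10 mol%), CH2Cl2, 40 °C
Reagents that add atoms: none
Why: Olefin cross-metathesis of the 1,1-disubstituted methacrylate with the allylic diol gives the trisubstituted enoate with the E (tiglate) geometry under thermodynamic control, while the tetrasubstituted butenolide and the trisubstituted enol-lactone alkenes are inert.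

**Compound list**

1 | but-2-yne-1,4-diol | OCC#CCO | starting material
2 | vinylmagnesium chloride | C=C[Mg]Cl | starting material
3 | carbon dioxide | O=C=O | starting material
4 | alkenylmagnesium chelate: tris(chloromagnesium) derivative of (2Z)-2-ethenylbut-2-ene-1,4-diol metallated at C3, vinyl trans to the C–Mg bond | C=C/C(CO[Mg]Cl)=C(/[Mg]Cl)CO[Mg]Cl | intermediate
5 | (2Z)-2,3-bis(hydroxymethyl)penta-2,4-dienoic acid | C=C/C(CO)=C(/C(=O)O)CO | intermediate
6 | 4-ethenyl-3-(hydroxymethyl)furan-2(5H)-one | C=CC1=C(CO)C(=O)OC1 | intermediate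
7 | 3-({[tert-butyl(dimethyl)silyl]oxy}methyl)-4-ethenylfuran-2(5H)-one | C=CC1=C(CO[Si](C)(C)C(C)(C)C)C(=O)OC1 | intermediate
8 | ozonide (1,2,4-trioxolan-3-yl derivative) of 7 | CC(C)(C)[Si](C)(C)OCC1=C(C2OCOO2)COC1=O | intermediate
9 | 4-({[tert-butyl(dimethyl)silyl]oxy}methyl)-5-oxo-2,5-dihydrofuran-3-carbaldehyde | O=CC1=C(CO[Si](C)(C)C(C)(C)C)C(=O)OC1 | intermediate
10 | methyl (2S)-3-bromo-2-methylpropanoate | COC(=O)[C@H](C)CBr | starting material
11 | (3S)-4-bromo-2-methoxy-3-methylbut-1-ene | COC(=C)[C@H](C)CBr | intermediate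
12 | methacryloyl chloride | CC(=C)C(=O)Cl | starting material
13 | [(2S)-3-methoxy-2-methylbut-3-en-1-yl]magnesium bromide | COC(=C)[C@H](C)C[Mg]Br | intermediate
14 | bis[(2S)-3-methoxy-2-methylbut-3-en-1-yl]zinc | COC(=C)[C@H](C)C[Zn]C[C@@H](C)C(=C)OC | intermediate
15 | alkylzinc alkoxide of (1S,3R)-1-[4-({[tert-butyl(dimethyl)silyl]oxy}methyl)-5-oxo-2,5-dihydrofuran-3-yl]-4-methoxy-3-methylpent-4-en-1-ol | O=C1OCC([C@@H](O[Zn]C[C@@H](C)C(=C)OC)C[C@@H](C)C(=C)OC)=C1CO[Si](C)(C)C(C)(C)C | intermediate
16 | (1S,3R)-1-[4-({[tert-butyl(dimethyl)silyl]oxy}methyl)-5-oxo-2,5-dihydrofuran-3-yl]-4-methoxy-3-methylpent-4-en-1-yl 2-methylprop-2-enoate | O=C1OCC([C@@H](OC(=O)C(C)=C)C[C@@H](C)C(=C)OC)=C1CO[Si](C)(C)C(C)(C)C | intermediate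
17 | methacrolein (2-methylprop-2-enal) | CC(=C)C=O | starting material
18 | (1S,3R)-1-[5-{[tert-butyl(dimethyl)silyl]oxy}-4-({[tert-butyl(dimethyl)silyl]oxy}methyl)furan-3-yl]-4-methoxy-3-methylpent-4-en-1-yl 2-methylprop-2-enoate | CC(C)(C)[Si](C)(C)OCc1c(O[Si](C)(C)C(C)(C)C)occ1[C@@H](OC(=O)C(C)=C)C[C@@H](C)C(=C)OC | intermediate
19 | silyl aldol: 16 carrying a 1-{[tert-butyl(dimethyl)silyl]oxy}-2-methylprop-2-en-1-yl group at the ring CH (C6), mixture at the two new centres | C=C(C)C(O[Si](C)(C)C(C)(C)C)C1OC(=O)C(CO[Si](C)(C)C(C)(C)C)=C1[C@@H](OC(=O)C(C)=C)C[C@@H](C)C(=C)OC | intermediate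
20 | (1S,3R)-1-[(2Z)-4-({[tert-butyl(dimethyl)silyl]oxy}methyl)-2-(2-methylprop-2-en-1-ylidene)-5-oxo-2,5-dihydrofuran-3-yl]-4-methoxy-3-methylpent-4-en-1-yl 2-methylprop-2-enoate | O=C1O/C(=C\C(C)=C)C([C@@H](OC(=O)C(C)=C)C[C@@H](C)C(=C)OC)=C1CO[Si](C)(C)C(C)(C)C | intermediate
21 | (1S,3R)-5-bromo-1-[(2Z)-4-({[tert-butyl(dimethyl)silyl]oxy}methyl)-2-(2-methylprop-2-en-1-ylidene)-5-oxo-2,5-dihydrofuran-3-yl]-3-methyl-4-oxopentyl 2-methylprop-2-enoate | O=C1O/C(=C\C(C)=C)C([C@@H](OC(=O)C(C)=C)C[C@@H](C)C(=O)CBr)=C1CO[Si](C)(C)C(C)(C)C | intermediate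
22 | (2E) isomer of 21 (C4 cis to C7 across C5=C6) | O=C1O/C(=C/C(C)=C)C([C@@H](OC(=O)C(C)=C)C[C@@H](C)C(=O)CBr)=C1CO[Si](C)(C)C(C)(C)C | intermediate
23 | bicyclic oxocarbenium bromide (C1=O+ bridged to C4, 4R) | CC(C)(C)[Si](C)(C)OCC1=C2/C(=C\[C@@]3(C)CCC(=[O+]3)[C@H](C)C[C@@H]2OC(=O)C(C)=C)OC1=O.[Br-] | intermediate
24 | (1S,4R,5E,8S,10R)-13-{[tert-butyl(dimethyl)silyl]oxy}-1,4-epoxy-1-hydroxy-8-(2-methylprop-2-enoyloxy)germacra-5,7(11)-dien-12,6-olide | CC(C)(C)[Si](C)(C)OCC1=C2/C(=C\[C@@]3(C)CC[C@](O)(O3)[C@H](C)C[C@@H]2OC(=O)C(C)=C)OC1=O | intermediate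
25 | (1S,4R,5E,8S,10R)-1,4-epoxy-1,13-dihydroxy-8-(2-methylprop-2-enoyloxy)germacra-5,7(11)-dien-12,6-olide | OCC1=C2/C(=C\[C@@]3(C)CC[C@](O)(O3)[C@H](C)C[C@@H]2OC(=O)C(C)=C)OC1=O | intermediate
26 | (1S,4R,5E,8S,10R)-13-acetoxy-1,4-epoxy-1-hydroxy-8-(2-methylprop-2-enoyloxy)germacra-5,7(11)-dien-12,6-olide | CC(=O)OCC1=C2/C(=C\[C@@]3(C)CC[C@](O)(O3)[C@H](C)C[C@@H]2OC(=O)C(C)=C)OC1=O | intermediate
27 | (2Z)-but-2-ene-1,4-diol | OC/C=C\CO | starting material
28 | (1S,4R,5E,8S,10R)-13-acetoxy-1,4-epoxy-1-hydroxy-8-[(2E)-4-hydroxy-2-methylbut-2-enoyloxy]germacra-5,7(11)-dien-12,6-olide (CNP0154520.1) | CC(=O)OCC1=C2/C(=C\[C@@]3(C)CC[C@](O)(O3)[C@H](C)C[C@@H]2OC(=O)/C(C)=C/CO)OC1=O | target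

**Step count**

Total steps: 10. Longest linear sequence: 9 (steps 1, 2, 3, 5, 6, 7, 8, 9, 10 from but-2-yne-1,4-diol; step 4 is a one-step side branch).

**Steps most likely to fail, with fallbacks**

Step 8 is the least certain step. The C2 radical may take the allylic C8–H by 1,5-hydrogen transfer or simply be reduced. The E isomer 22 may be too scarce at the photostationary state. The C4 cation may lose a proton instead of being trapped, or be trapped on the wrong face. The fallback moves the ring closure to a polar C5=C6 condensation and keeps a radical C2–C3 bond formation between two molecules. It sets out from 16 and returns at 25.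
- Ester 16 with NBS/H2O (as in step 7) gives bromomethyl ketone F1.
- F1 with isoprene (10 equiv) under the step 8 photoredox conditions gives, by radical addition, oxidation and ketone capture at the tertiary allyl terminus, the 5-methyl-5-vinyl tetrahydrofuran-2-ol F2. This forms as both C4 epimers; the 4R epimer is separated by chromatography.
- OsO4 (cat.)/NaIO4 cleaves the electron-rich vinyl group of F2 to the non-enolisable aldehyde F3.
- TBSOTf/Et3N then DBU (the intramolecular version of step 6) closes the ten-membered ring and silylates the hemiketal, giving bis-silyl ether F4.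
- HF·pyridine converts F4 into 25, which is acetylated as in step 9.

Step 6 is the second risk. The silyl triflate can ionise the furfuryl-type C8 ester of silyloxyfuran 18 or attack the enol ether. The amidine step can expel the C13 silyloxy group from the dienolate instead of the aldol oxygen. Methacrolein may add 1,4 or polymerise. The fallback avoids both the silyl triflate and the amidine base; it sets out from 16 and returns at 20. The lithium dienolate of 16 (LiHMDS, THF, −78 °C, 5 min) is trapped with methacrolein and the free vinylogous aldol adduct F5 is isolated. F5 is then dehydrated under neutral conditions with the Burgess reagent (benzene, 50 °C). Only C6–H is available for the syn-elimination, so 20 results, as an E/Z mixture that step 8 accepts.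

Step 5 is the third risk. The homoallylic Grignard reagent 13 can rearrange through a cyclopropylcarbinyl form. Residual magnesium salts or the very electrophilic aldehyde 9 can cause uncatalysed, unselective addition. The zinc alkoxide 15 can translactonise before it is acylated. The fallback sets C8 by reduction instead of addition; it sets out from 9 (with Grignard reagent 13) and returns at 16. Addition of 13 to 9 at −78 °C without catalyst gives the C8-epimeric alcohols F6. Dess–Martin periodinane buffered with NaHCO3 gives the ketone F7. Reduction with (R)-Me-CBS oxazaborolidine and catecholborane at −78 °C (butenolidyl as the large group; catecholborane spares the enol ether) gives the (1S)-alcohol F8. Immediate acylation of F8 with 12, Et3N and DMAP gives 16.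

**Further compounds**

F1 | step 8 | (1S,3R)-5-bromo-1-[4-({[tert-butyl(dimethyl)silyl]oxy}methyl)-5-oxo-2,5-dihydrofuran-3-yl]-3-methyl-4-oxopentyl 2-methylprop-2-enoate | O=C1OCC([C@@H](OC(=O)C(C)=C)C[C@@H](C)C(=O)CBr)=C1CO[Si](C)(C)C(C)(C)C
F2 | step 8 | (1S,3R)-1-[4-({[tert-butyl(dimethyl)silyl]oxy}methyl)-5-oxo-2,5-dihydrofuran-3-yl]-3-[(5R)-5-ethenyl-2-hydroxy-5-methyltetrahydrofuran-2-yl]butyl 2-methylprop-2-enoate (hemiketal carbon as anomeric mixture) | C=C[C@@]1(C)CCC(O)(O1)[C@H](C)C[C@H](OC(=O)C(C)=C)C2=C(CO[Si](C)(C)C(C)(C)C)C(=O)OC2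
F3 | step 8 | (1S,3R)-1-[4-({[tert-butyl(dimethyl)silyl]oxy}methyl)-5-oxo-2,5-dihydrofuran-3-yl]-3-[(5R)-5-formyl-2-hydroxy-5-methyltetrahydrofuran-2-yl]butyl 2-methylprop-2-enoate | O=C[C@@]1(C)CCC(O)(O1)[C@H](C)C[C@H](OC(=O)C(C)=C)C2=C(CO[Si](C)(C)C(C)(C)C)C(=O)OC2
F4 | step 8 | 1-O-tert-butyldimethylsilyl ether of 24 | CC(C)(C)[Si](C)(C)OCC1=C2/C(=C\[C@@]3(C)CC[C@](O[Si](C)(C)C(C)(C)C)(O3)[C@H](C)C[C@@H]2OC(=O)C(C)=C)OC1=O
F5 | step 6 | (1S,3R)-1-[4-({[tert-butyl(dimethyl)silyl]oxy}methyl)-2-(1-hydroxy-2-methylprop-2-en-1-yl)-5-oxo-2,5-dihydrofuran-3-yl]-4-methoxy-3-methylpent-4-en-1-yl 2-methylprop-2-enoate (mixture at the two new centres) | C=C(C)C(O)C1OC(=O)C(CO[Si](C)(C)C(C)(C)C)=C1[C@@H](OC(=O)C(C)=C)C[C@@H](C)C(=C)OC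
F6 | step 5 | 3-({[tert-butyl(dimethyl)silyl]oxy}methyl)-4-[(3R)-1-hydroxy-4-methoxy-3-methylpent-4-en-1-yl]furan-2(5H)-one (both C1 epimers of the side chain) | O=C1OCC(C(O)C[C@@H](C)C(=C)OC)=C1CO[Si](C)(C)C(C)(C)C
F7 | step 5 | 3-({[tert-butyl(dimethyl)silyl]oxy}methyl)-4-[(3R)-4-methoxy-3-methylpent-4-enoyl]furan-2(5H)-one | O=C1OCC(C(=O)C[C@@H](C)C(=C)OC)=C1CO[Si](C)(C)C(C)(C)C
F8 | step 5 | 3-({[tert-butyl(dimethyl)silyl]oxy}methyl)-4-[(1S,3R)-1-hydroxy-4-methoxy-3-methylpent-4-en-1-yl]furan-2(5H)-one | O=C1OCC([C@@H](O)C[C@@H](C)C(=C)OC)=C1CO[Si](C)(C)C(C)(C)C
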